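**Retrosynthetic overview**

1. Numbering of the target bicycle (3,7-dioxabicyclo[3.3.0]octane): C1 = acetoxy-bearing ring-fusion carbon, C2 = ArCH, O3, C4 = CH2, C5 = ring-fusion CH, C6 = ArCH, O7, C8 = CH2. The phenol silyl groups and the acetate are taken off the plan first; the bicycle 18 is then cut at C4–C5 and at O7–C6 in one step.
2. Both bonds come from one monocyclic 1,3-dioxane, 15. Its acetal carbon becomes C4, its O3–C4(aryl) unit becomes O3–C2, its C5 (OH, E-styryl) becomes C1, and its O1–C6H2 unit becomes O7–C8.
3. Enabling feature: in 15 the formaldehyde acetal carbon is joined through O3–C4–C5 to the internal carbon of the (E)-styryl group, so opening of the C2–O1 bond gives a 4-arylbut-3-enyl oxocarbenium ion set up for a five-ring Prins closure. The oxygen that is released (O1) stays tied through C6 to C5 and is placed to close the second five-membered ring, and the alkene terminus carries the cation-stabilising aryl group.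
4. 15 comes from 4-aryl-1,3-dioxan-5-one 12 by axial addition of the alkenylcerium reagent made from iodide 3. 12 comes from an Evans glycolate aldol (sets C2), reduction, formal formation, debenzylation and oxidation; both aryl units come from vanillin.
5. Ring order: temporary 1,3-dioxane, then its contraction to the tetrahydrofuran C1–C2–O3–C4–C5 (C4–C5 bond), then the tetrahydrofuran C5–C6–O7–C8–C1 (O7–C6 bond).

Key step: step 10

Remark: Ar = 3-methoxy-4-(triisopropylsilyloxy)phenyl throughout; vanillin, (S)-4-benzyloxazolidin-2-one and benzyloxyacetyl chloride are taken as the commercial starting materials.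

**Route**

Step 1
Reactants: 1 vanillin (4-hydroxy-3-methoxybenzaldehyde)
Product: 2 3-methoxy-4-(triisopropylsilyloxy)benzaldehyde (ArCHO)
Conditions: iPr3SiCl, imidazole, DMF, 0 °C to rt
Reagents that add atoms: chlorotriisopropylsilane, CC(C)[Si](Cl)(C(C)C)C(C)C
Why: Silyl ether formation on the phenol gives a protecting group that should survive base, hydride and Lewis acid at low temperature, keeps the ring electron-rich and is removed by fluoride at the end.

Step 2
Reactants: 2 3-methoxy-4-(triisopropylsilyloxy)benzaldehyde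
Product: 3 (E)-ArCH=CHI, (E)-1-(2-iodoethenyl)-3-methoxy-4-(triisopropylsilyloxy)benzene
Conditions: CHI3, CrCl2, THF, 0 °C to rt
Reagents that add atoms: iodoform, IC(I)I
Why: Takai olefination: the geminal dichromium species from iodoform adds to the aldehyde and eliminates anti, which should give the E iodoalkene.

Step 3
Reactants: 4 (S)-4-benzyloxazolidin-2-one; 5 benzyloxyacetyl chloride
Product: 6 (S)-4-benzyl-3-[(benzyloxy)acetyl]oxazolidin-2-one
Conditions: Et3N, DMAP (cat.), CH2Cl2, 0 °C to rt
Reagents that add atoms: none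
Why: DMAP-catalysed N-acylation of the oxazolidinone attaches the glycolate unit to the auxiliary without touching its stereocentre.

Step 4
Reactants: 6 (S)-4-benzyl-3-[(benzyloxy)acetyl]oxazolidin-2-one; 2 ArCHO
Product: 8 (4S)-4-benzyl-3-[(2S,3R)-3-Ar-2-(benzyloxy)-3-hydroxypropanoyl]oxazolidin-2-one, via Z-dibutylboron enolate 7 (not isolated)
Conditions: Bu2BOTf, Et3N, CH2Cl2, −78 to 0 °C; 2, −78 to 0 °C; pH 7 buffer, MeOH, H2O2, 0 °C
Reagents that add atoms: none
Why: Evans syn-aldol reaction: the Z boron enolate reacts through a chair (Zimmerman–Traxler) transition state on the face away from the benzyl group of the auxiliary, which should set the 2S,3R pair; the carbinol carbon (3R) becomes C2 of the target.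

Step 5
Reactants: 8 the aldol adduct
Product: 9 (1R,2R)-1-Ar-2-(benzyloxy)propane-1,3-diol
Conditions: LiBH4, MeOH (1 equiv), THF, 0 °C
Reagents that add atoms: none
Why: Reductive cleavage of the N-acyl oxazolidinone by borohydride releases the auxiliary and gives the primary alcohol without epimerisation, so the 1,3-diol stands free while the middle oxygen stays benzylated.

Step 6
Reactants: 9 (1R,2R)-1-Ar-2-(benzyloxy)propane-1,3-diol
Product: 10 (4R,5R)-4-Ar-5-(benzyloxy)-1,3-dioxane
Conditions: CH2(OMe)2 (solvent), LiBr, TsOH·H2O (cat.), rt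
Reagents that add atoms: dimethoxymethane, COCOC
Why: Acid-catalysed transacetalisation with dimethoxymethane can close only the six-membered formal across the free 1,3-diol and installs the carbon that becomes C4 of the target; the mild Brønsted acid is chosen to keep the electron-rich benzylic C–O bond from ionising, and any epimer formed there would be a separable diastereomer at this stage.

Step 7
Reactants: 10 (4R,5R)-4-Ar-5-(benzyloxy)-1,3-dioxane
Product: 11 (4R,5R)-4-Ar-1,3-dioxan-5-ol
Conditions: H2 (1 atm), 10% Pd/C, EtOAc, rt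
Reagents that add atoms: none
Why: Hydrogenolysis of the unhindered O-benzyl ether under neutral conditions should be much faster than cleavage of the secondary benzylic C–O bond that is part of the acetal ring, and the aryl silyl ether is inert.

Step 8
Reactants: 11 (4R,5R)-4-Ar-1,3-dioxan-5-ol
Product: 12 (4R)-4-Ar-1,3-dioxan-5-one
Conditions: Dess–Martin periodinane, NaHCO3, CH2Cl2, 0 °C to rt
Reagents that add atoms: none
Why: Dess–Martin oxidation under buffered, non-enolising conditions should give the ketone with the benzylic alpha stereocentre intact; the ketone is used crude.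

Step 9
Reactants: 12 (4R)-4-Ar-1,3-dioxan-5-one; 3 (E)-ArCH=CHI
Product: 15 (4R,5S)-4-Ar-5-[(E)-2-Ar-ethenyl]-1,3-dioxan-5-ol, via alkenyllithium 13 (not isolated), via alkenylcerium dichloride 14 (not isolated)
Conditions: 3, t-BuLi (2 equiv), Et2O, −78 °C; CeCl3, THF, −78 °C; 12, −78 °C; aq NH4Cl
Reagents that add atoms: none
Why: Iodine–lithium exchange with retention of alkene geometry followed by organocerium 1,2-addition: the weakly basic cerium reagent should add faster than it enolises the alpha-aryl ketone, and it should enter axially (the usual course for 1,3-dioxan-5-ones, which have ring oxygens in place of 1,3-diaxial C–H bonds and here no substituent at C2) with the 4-aryl group equatorial, placing the styryl group cis to the aryl group and setting the tertiary carbinol centre (S).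

Step 10
Reactants: 15 (4R,5S)-4-Ar-5-[(E)-2-Ar-ethenyl]-1,3-dioxan-5-ol
Product: 18 (1S,2R,5R,6S)-2,6-di-Ar-3,7-dioxabicyclo[3.3.0]octan-1-ol, via trimethylsilyl ether 16 (not isolated), via silylated bicycle 17 (not isolated)
Conditions: Me3SiOTf (1.3 equiv), 2,6-di-tert-butyl-4-methylpyridine (1.5 equiv), CH2Cl2 (0.01 M), −78 to −30 °C; then aq citric acid, MeOH, 0 °C
Reagents that add atoms: none
Why: Proposed new method: after silylation of the tertiary alcohol (16), the silyl cation should bind the less hindered acetal oxygen O1 of the dioxane and ionise the C2–O1 bond to the oxocarbenium ion H2C=O(+)–C4 held on the benzylic oxygen, whose carbon is attacked by the internal carbon of the (E)-styryl group (first ring, five-membered, 5-exo-trig with respect to the alkene and endo with respect to the C=O(+) bond), which contracts the six-membered acetal ring to the tetrahydrofuran and leaves a 3-methoxy-4-silyloxybenzyl cation; the Me3SiOCH2 oxygen released from the acetal carbon then closes onto that cation (second ring, five-membered, 5-exo-trig C–O closure) and passes the silyl cation on, so that the net event is an isomerisation of the 1,3-dioxane to the 3,7-dioxabicyclo[3.3.0]octane 17, which is desilylated to 18 on work-up. The closest known reaction types are the oxonium-Prins cyclisation of homoallylic ethers that carry a styrene-type alkene, which forms tetrahydrofurans by bonding at the internal alkene carbon with capture of the benzylic cation, and the Lewis-acid opening of cyclic acetals of allylic diols in the Prins–pinacol synthesis of tetrahydrofurans; new here are the ring formaldehyde acetal as the one-carbon unit and termination by the very oxygen that the acetal releases. The ring-fusion carbon C5 is set by what can close: only the cation whose benzylic carbon lies cis to the CH2OSiMe3 arm can give the bicycle (a trans-fused one is out of reach), while the cation formed on the other alkene face finds no nucleophile within reach (the neighbouring oxygen is deliberately a silyl ether and not the acetate) and should return to the alkene and the oxocarbenium ion by retro-Prins fragmentation, so that closure to the cis-fused bicycle drains the equilibrium. C6 is set in the capture of the cation, which should react in the rotamer that holds H-6, not the aryl group, beside the new C4–C5 bond (overall anti addition across the E alkene), and this puts the aryl group exo, as in the quinone-methide closures that lead to pinoresinol-type lignans. The step needs ionisation of C2–O1 and not of C2–O3 (secured by the primary against the hindered benzylic oxygen), bond formation at the internal and not the terminal alkene carbon, that is no Prins–pinacol or 2-oxonia-Cope course (secured by the electron-rich aryl group on the terminus, which makes the benzylic cation by far the better one), and survival of the tertiary allylic and the benzylic C–O bonds (secured by the silyl ether form of the tertiary oxygen, the inductive effect of the flanking C–O bonds, the hindered base and the low temperature).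

Step 11
Reactants: 18 (1S,2R,5R,6S)-2,6-di-Ar-3,7-dioxabicyclo[3.3.0]octan-1-ol
Product: 19 (1S,2R,5R,6S)-2,6-di-Ar-3,7-dioxabicyclo[3.3.0]octan-1-yl acetate
Conditions: Ac2O, DMAP, Et3N, CH2Cl2, 40 °C
Reagents that add atoms: acetic anhydride, CC(=O)OC(C)=O
Why: DMAP-catalysed (Steglich-type) acylation through the N-acetylpyridinium ion is the standard way to esterify a hindered tertiary alcohol under non-acidic conditions, and no stereocentre is touched.

Step 12
Reactants: 19 (1S,2R,5R,6S)-2,6-di-Ar-3,7-dioxabicyclo[3.3.0]octan-1-yl acetate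
Product: 20 1-acetoxypinoresinol, (1S,2R,5R,6S)-2,6-bis(4-hydroxy-3-methoxyphenyl)-3,7-dioxabicyclo[3.3.0]octan-1-yl acetate
Conditions: Bu4NF, AcOH, THF, 0 °C
Reagents that add atoms: none
Why: Fluoride-induced cleavage of the two aryl silyl ethers is fast at 0 °C, and the acetic acid buffer should keep the medium from becoming basic enough to cleave or shift the tertiary acetate.

**Compound list**

1 | vanillin | COc1cc(C=O)ccc1O | starting material
2 | 3-methoxy-4-(triisopropylsilyloxy)benzaldehyde (ArCHO) | COc1cc(C=O)ccc1O[Si](C(C)C)(C(C)C)C(C)C | intermediate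
3 | (E)-1-(2-iodoethenyl)-3-methoxy-4-(triisopropylsilyloxy)benzene | COc1cc(/C=C/I)ccc1O[Si](C(C)C)(C(C)C)C(C)C | intermediate
4 | (S)-4-benzyloxazolidin-2-one | O=C1OC[C@H](Cc2ccccc2)N1 | starting material
5 | benzyloxyacetyl chloride | O=C(Cl)COCc1ccccc1 | starting material
6 | (S)-4-benzyl-3-[(benzyloxy)acetyl]oxazolidin-2-one | O=C1OC[C@H](Cc2ccccc2)N1C(=O)COCc1ccccc1 | intermediate
7 | Z-dibutylboron enolate of 6 (not isolated) | CCCCB(CCCC)O/C(=C\OCc1ccccc1)N1C(=O)OC[C@@H]1Cc1ccccc1 | intermediate
8 | (4S)-4-benzyl-3-[(2S,3R)-3-Ar-2-(benzyloxy)-3-hydroxypropanoyl]oxazolidin-2-one | O=C1OC[C@H](Cc2ccccc2)N1C(=O)[C@@H](OCc1ccccc1)[C@H](O)c1ccc(O[Si](C(C)C)(C(C)C)C(C)C)c(OC)c1 | intermediate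
9 | (1R,2R)-1-Ar-2-(benzyloxy)propane-1,3-diol | OC[C@@H](OCc1ccccc1)[C@H](O)c1ccc(O[Si](C(C)C)(C(C)C)C(C)C)c(OC)c1 | intermediate
10 | (4R,5R)-4-Ar-5-(benzyloxy)-1,3-dioxane | C1OC[C@@H](OCc2ccccc2)[C@@H](c2ccc(O[Si](C(C)C)(C(C)C)C(C)C)c(OC)c2)O1 | intermediate
11 | (4R,5R)-4-Ar-1,3-dioxan-5-ol | C1OC[C@@H](O)[C@@H](c2ccc(O[Si](C(C)C)(C(C)C)C(C)C)c(OC)c2)O1 | intermediate
12 | (4R)-4-Ar-1,3-dioxan-5-one | C1OCC(=O)[C@@H](c2ccc(O[Si](C(C)C)(C(C)C)C(C)C)c(OC)c2)O1 | intermediate
13 | (E)-2-Ar-ethenyllithium (not isolated) | [Li]/C=C/c1ccc(O[Si](C(C)C)(C(C)C)C(C)C)c(OC)c1 | intermediate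
14 | (E)-2-Ar-ethenylcerium dichloride (not isolated) | Cl[Ce](Cl)/C=C/c1ccc(O[Si](C(C)C)(C(C)C)C(C)C)c(OC)c1 | intermediate
15 | (4R,5S)-4-Ar-5-[(E)-2-Ar-ethenyl]-1,3-dioxan-5-ol | C1OC[C@@](O)(/C=C/c2ccc(O[Si](C(C)C)(C(C)C)C(C)C)c(OC)c2)[C@@H](c2ccc(O[Si](C(C)C)(C(C)C)C(C)C)c(OC)c2)O1 | intermediate
16 | trimethylsilyl ether of 15 (not isolated) | C1OC[C@@](O[Si](C)(C)C)(/C=C/c2ccc(O[Si](C(C)C)(C(C)C)C(C)C)c(OC)c2)[C@@H](c2ccc(O[Si](C(C)C)(C(C)C)C(C)C)c(OC)c2)O1 | intermediate
17 | trimethylsilyl ether of 18 (not isolated) | COc1cc([C@H]2OC[C@]3(O[Si](C)(C)C)[C@@H](c4ccc(O[Si](C(C)C)(C(C)C)C(C)C)c(OC)c4)OC[C@H]23)ccc1O[Si](C(C)C)(C(C)C)C(C)C | intermediate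
18 | (1S,2R,5R,6S)-2,6-di-Ar-3,7-dioxabicyclo[3.3.0]octan-1-ol (bis-silyl ether of 1-hydroxypinoresinol) | COc1cc([C@H]2OC[C@]3(O)[C@@H](c4ccc(O[Si](C(C)C)(C(C)C)C(C)C)c(OC)c4)OC[C@H]23)ccc1O[Si](C(C)C)(C(C)C)C(C)C | intermediate
19 | (1S,2R,5R,6S)-2,6-di-Ar-3,7-dioxabicyclo[3.3.0]octan-1-yl acetate | COc1cc([C@H]2OC[C@]3(OC(C)=O)[C@@H](c4ccc(O[Si](C(C)C)(C(C)C)C(C)C)c(OC)c4)OC[C@H]23)ccc1O[Si](C(C)C)(C(C)C)C(C)C | intermediate
20 | 1-acetoxypinoresinol | COc1cc([C@H]2OC[C@]3(OC(C)=O)[C@@H](c4ccc(O)c(OC)c4)OC[C@H]23)ccc1O | target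

**Step count**

Total: 12 steps. Longest linear sequence: 10 steps (steps 1, 4, 5, 6, 7, 8, 9, 10, 11, 12, from vanillin).

**Steps most likely to fail**

First, step 10, which carries the proposed new method. What may go wrong: the acetal may open in the other sense (C2–O3), which would lead into an isomeric ring system; the tertiary allylic C–O bond or an electron-rich benzylic C–O bond may ionise instead of the acetal, with epimerisation at C2 or C6; the oxocarbenium ion may bond to the alkene terminus and follow a Prins–pinacol or 2-oxonia-Cope course; and the alkene may react on the face that leaves the benzylic cation trans to the CH2O arm, so that ring closure is impossible and material is lost by elimination. Fallback for step 10, by known chemistry, which sets out from ketone 12 and comes back to the route at compound 18: the cerium enolate of tert-butyl acetate (LiN(iPr)2, then CeCl3, THF, −78 °C) is added axially to 12, in the same sense as in step 9, and should give tert-butyl 2-[(4R,5S)-4-Ar-5-hydroxy-1,3-dioxan-5-yl]acetate F1 as the tertiary alcohol. Its alkoxide–enolate dianion (LiN(iPr)2, 2.2 equiv, THF, −78 °C) is silylated on both oxygens with Me3SiCl to the ketene acetal {1-tert-butoxy-2-[(4R,5S)-4-Ar-5-(trimethylsilyloxy)-1,3-dioxan-5-yl]ethenyl}oxy(trimethyl)silane F2 which with catalytic Me3SiOTf at −78 °C should undergo an intramolecular Mukaiyama-type alkylation by the opened formaldehyde acetal and give tert-butyl (4S,5R)-5-Ar-4-(trimethylsilyloxy)-4-[(trimethylsilyloxy)methyl]oxolane-3-carboxylate F3 as a mixture of C3 epimers. Trifluoroacetic acid in CH2Cl2 at 0 °C removes the trimethylsilyl and tert-butyl groups, and the hydroxy acid lactonises onto the CH2OH arm to the cis-fused lactone (1S,2R,5S)-2-Ar-1-hydroxy-3,7-dioxabicyclo[3.3.0]octan-6-one F4 in which the ring fusion is enforced by the lactone and not by a facial preference (the epimer that cannot lactonise is removed as the free acid). Separately, silylation of commercial 4-bromo-2-methoxyphenol (iPr3SiCl, imidazole) gives (4-bromo-2-methoxyphenoxy)triisopropylsilane F5 and bromine–lithium exchange with n-BuLi at −78 °C turns it into 3-methoxy-4-(triisopropylsilyloxy)phenyllithium F6 which adds once to the lactone at −78 °C to give the aryl ketone [(3S,4S,5R)-5-Ar-4-hydroxy-4-(hydroxymethyl)oxolan-3-yl](Ar)methanone F7 in equilibrium with its hemiketal. NaBH4 reduces this ketone to the benzylic triol (2R,3S,4R)-2-Ar-4-[Ar(hydroxy)methyl]-3-(hydroxymethyl)oxolan-3-ol F8 and catalytic camphorsulfonic acid then closes the second ring through the benzylic cation, which should place the aryl group exo and give 18.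

Second, step 9. What may go wrong: enolisation of the alpha-aryl ketone by the organometallic reagent, which would erode the only stereocentre the ketone carries; incomplete axial selectivity of the bulky alkenyl reagent; and partial loss of alkene geometry during the iodine–lithium exchange. Fallback for step 9, which sets out from iodide 3 and ketone 12 and comes back to the route at compound 15: two equivalents of LiN(iPr)2 convert 3 by elimination and deprotonation into lithium 2-Ar-acetylide F9 which is a small and much less basic nucleophile with a strong axial preference. Its addition to 12 in the presence of CeCl3 should give the propargylic alcohol (4R,5S)-4-Ar-5-(2-Ar-ethynyl)-1,3-dioxan-5-ol F10 and hydroxyl-directed trans-hydroalumination with sodium bis(2-methoxyethoxy)aluminium hydride in THF, followed by protonolysis, should then give the E alkene 15.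

Third, step 11. What may go wrong: sluggish acylation of the hindered ring-fusion tertiary alcohol, and under forcing conditions loss of the aryl silyl ethers with scrambling of acetyl groups onto the phenols. Fallback for step 11, which sets out from compound 18 and comes back to the route at the target 20: Bu4NF in THF removes both silyl groups to give 1-hydroxypinoresinol F11 whose exhaustive acetylation (Ac2O, DMAP, pyridine, 60 °C), where forcing conditions do no harm, gives the triacetate 1-acetoxypinoresinol diacetate F12 from which pyrrolidine in CH2Cl2 at 0 °C cleaves only the two aryl acetates, far more reactive than the tertiary alkyl acetate, to give 20.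

Further compounds
F1 | step 10 | tert-butyl 2-[(4R,5S)-4-Ar-5-hydroxy-1,3-dioxan-5-yl]acetate | C1OC[C@@](O)(CC(=O)OC(C)(C)C)[C@@H](c2ccc(O[Si](C(C)C)(C(C)C)C(C)C)c(OC)c2)O1
F2 | step 10 | {1-tert-butoxy-2-[(4R,5S)-4-Ar-5-(trimethylsilyloxy)-1,3-dioxan-5-yl]ethenyl}oxy(trimethyl)silane | C1OC[C@@](O[Si](C)(C)C)(C=C(O[Si](C)(C)C)OC(C)(C)C)[C@@H](c2ccc(O[Si](C(C)C)(C(C)C)C(C)C)c(OC)c2)O1
F3 | step 10 | tert-butyl (4S,5R)-5-Ar-4-(trimethylsilyloxy)-4-[(trimethylsilyloxy)methyl]oxolane-3-carboxylate (both C3 epimers) | C[Si](C)(C)OC[C@]1(O[Si](C)(C)C)[C@@H](c2ccc(O[Si](C(C)C)(C(C)C)C(C)C)c(OC)c2)OCC1C(=O)OC(C)(C)C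
F4 | step 10 | (1S,2R,5S)-2-Ar-1-hydroxy-3,7-dioxabicyclo[3.3.0]octan-6-one | O=C1OC[C@]2(O)[C@@H](c3ccc(O[Si](C(C)C)(C(C)C)C(C)C)c(OC)c3)OC[C@H]12
F5 | step 10 | (4-bromo-2-methoxyphenoxy)triisopropylsilane | COc1cc(Br)ccc1O[Si](C(C)C)(C(C)C)C(C)C
F6 | step 10 | 3-methoxy-4-(triisopropylsilyloxy)phenyllithium | [Li]c1ccc(O[Si](C(C)C)(C(C)C)C(C)C)c(OC)c1
F7 | step 10 | [(3S,4S,5R)-5-Ar-4-hydroxy-4-(hydroxymethyl)oxolan-3-yl](Ar)methanone | OC[C@]1(O)[C@@H](c2ccc(O[Si](C(C)C)(C(C)C)C(C)C)c(OC)c2)OC[C@@H]1C(=O)c1ccc(O[Si](C(C)C)(C(C)C)C(C)C)c(OC)c1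
F8 | step 10 | (2R,3S,4R)-2-Ar-4-[Ar(hydroxy)methyl]-3-(hydroxymethyl)oxolan-3-ol (both carbinol epimers) | OC[C@]1(O)[C@@H](c2ccc(O[Si](C(C)C)(C(C)C)C(C)C)c(OC)c2)OC[C@@H]1C(O)c1ccc(O[Si](C(C)C)(C(C)C)C(C)C)c(OC)c1
F9 | step 9 | lithium 2-Ar-acetylide | [Li]C#Cc1ccc(O[Si](C(C)C)(C(C)C)C(C)C)c(OC)c1
F10 | step 9 | (4R,5S)-4-Ar-5-(2-Ar-ethynyl)-1,3-dioxan-5-ol | C1OC[C@@](O)(C#Cc2ccc(O[Si](C(C)C)(C(C)C)C(C)C)c(OC)c2)[C@@H](c2ccc(O[Si](C(C)C)(C(C)C)C(C)C)c(OC)c2)O1
F11 | step 11 | 1-hydroxypinoresinol, (1S,2R,5R,6S)-2,6-bis(4-hydroxy-3-methoxyphenyl)-3,7-dioxabicyclo[3.3.0]octan-1-ol | COc1cc([C@H]2OC[C@]3(O)[C@@H](c4ccc(O)c(OC)c4)OC[C@H]23)ccc1O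
F12 | step 11 | 1-acetoxypinoresinol diacetate (triacetate of F11) | COc1cc([C@H]2OC[C@]3(OC(C)=O)[C@@H](c4ccc(OC(C)=O)c(OC)c4)OC[C@H]23)ccc1OC(C)=O
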